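Late in the grey run, at 10.0 min, substrate stood at 5% of the charge and first product at 3%, so first product had fallen back from the 19% I read at 1.50 min.

| setting | green | grey | north-west | west | north-east | south | east |
|---|---|---|---|---|---|---|---|
| substrate | 0.20 M | 0.20 M | 0.20 M | 0.20 M | 0.20 M | 0.20 M | 0.20 M |
| reagent | 0.14 M | 1.8 M | 0.100 M | 0.200 M | 0.400 M | 0.800 M | 1.50 M |
| remark | run made earlier | run made earlier |  |  |  |  |  |
| time |  |  | 15 min | 15 min | 15 min | 15 min | 15 min |

- green (time / min: first product / %, substrate / %): 2.00: 4, 92; 4.00: 7, 90; 6.00: 7, 85; 8.00: 10, 83; 10.0: 9, 78
- grey (time / min: first product / %, substrate / %): 0.833: 14, 71; 1.50: 19, 56; 3.00: 14, 33; 6.00: 5, 14; 10.0: 3, 5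

(each reading ± 1.5 percentage points)

- [first product] at the end for north-west, west, north-east, south, east, in this order
- how that number moves from the first to the last of them (rises all the way / falls, then rises / rises, then falls / falls all the way / hardly changes)

- "hardly changes" means that all values lie within two and a half points (for a concentration: within two and a half percent of the largest)

From the grey readings I read a substrate lifetime of 2.71 min, and from the green readings 40.2 min. That is 14.8 times as long with 12.9 times less reagent, so I took the lifetime as inversely proportional to reagent (pseudo-first-order).

I called the time passed over that lifetime the dose, and the dose at the grey reading of highest first product the peak dose, 0.580. I assumed that this dose held for every charge.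

With reagent held at its full charge, I reckoned that the east flask should reach it at 1.88 min, south at 3.53 min and north-east at 7.06 min. For west the same reckoning gave 14.1 min, just sooner than the end, and for north-west 28.2 min, later than the end.

But reagent is used, so I replaced its falling curve by its mean. Reaching the peak dose at the end needed a mean of 0.188 M. Counting one reagent per substrate lost and one more for what the grey flask had lost beyond first product, the use was 0.138 M. I therefore expected the row to turn near a charge of 0.257 M.

The forecast, reckoned differently, put first product at 0.022 M, 0.032 M, 0.033 M, 0.019 M and 0.003 M, from north-west to east, with north-east at 16.5% of the charge, so the row rises, then falls. It assumed that “one reagent is consumed per substrate lost and one per product destroyed”.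

The flasks ended at 0.0165 M, 0.0230 M, 0.0230 M, 0.0116 M and 0.00184 M, from north-west to east, with north-east at 11.5% of the charge, so the row rises, then falls, turning at a reagent charge of 0.29 M.

    substrate + reagent → first product (k = 0.00280 M⁻¹ s⁻¹)
    substrate + reagent → other mono adduct (k = 8.70 × 10⁻⁴ M⁻¹ s⁻¹)
    reagent + first product → double product (k = 0.00840 M⁻¹ s⁻¹)
    reagent + other mono adduct → double product (k = 0.00570 M⁻¹ s⁻¹)
    first product ⇌ isomer of the product (K = 28.0, k = 9.10 × 10⁻⁴ s⁻¹)

With the mean of the first and last reagent, north-west had a dose of 0.231, less than the peak dose, yet at 15.0 min first product there was made 1.02 times as fast as it was used up, each step taken net, against 2.04 at 5.79 min. South had a dose of 1.99, more than the peak dose, which gives substrate 13.7%, and the south flask held 13.7%.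

Readings and results were computed for substances that don't exist; noise was put on by code.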